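**Plan**

1. Numbering (eudesmane): ring A = C1–C5 + C10, ring B = C5–C10, C14 = methyl on C10, C15 = CH2O carbon on C4, C11–C13 = acrylate on C7. Retrosynthetic cuts, in order: ester O–C15 (Mitsunobu); C4–C15 (enol triflate plus stannylmethanol) back to a C4 ketone; then C5–C10 and C2–C3 together; then C7–C6 (copper SN2′) and C7–C11 (Morita–Baylis–Hillman).
2. Enabling feature: with C4 as a ketone, its two α-carbons C3 and C5 form a 1,3-bis-nucleophile, and C10–C1–C2 maps onto a β,β-disubstituted enal (C10 = β-carbon, C2 = carbonyl carbon). A [3+3] Michael/aldol condensation therefore folds acyclic keto-enal 11 into the decalin enone 14.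
3. Forward order: geranyl acetate → C7 aldehyde → acrylate attached (MBH) → allylic bromide → 3-oxobutyl arm by SN2′ → keto-enal → ring B (C5–C10), then ring A (C2–C3), in one pot → C3=C4 enol triflate → C15 → (Z)-p-coumarate.
4. Stereochemistry: C7 from the chiral copper catalyst (step 4); C10 from the chiral amine in the key step, matched with C7 through a chair; C5 by equilibration to the trans ring fusion; E-enal from geranyl acetate; Z-cinnamate from a Still–Gennari olefination.

Key step: step 8

Assumption: the sense of induction of the CuBr·SMe2/Taniaphos catalyst on this new allylic bromide cannot be predicted with certainty, so the ligand enantiomer that gives (3R)-8 is fixed in a first run (correlation at the stage of 14); all structures are drawn for that enantiomer. Z-cinnamates are handled with exclusion of light.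

**Route**

Step 1
Reactants: 1 geranyl acetate
Product: 2 (2E)-3-methyl-6-oxohex-2-en-1-yl acetate
Conditions: O3 (1.0 equiv, Sudan red 7B end point), CH2Cl2, −78 °C; then Me2S, −78 °C → rt
Reagents that add atoms: ozone, [O-][O+]=O
Why: Chemoselective ozonolysis, because the distal trisubstituted alkene is more electron-rich than the one deactivated by the allylic acetate; the aldehyde carbon becomes C7.

Step 2
Reactants: 2 (2E)-3-methyl-6-oxohex-2-en-1-yl acetate; 3 methyl acrylate
Product: 4 methyl (6E)-8-acetoxy-3-hydroxy-6-methyl-2-methylideneoct-6-enoate (racemic)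
Conditions: DABCO (1 equiv), 3 (3 equiv), 1,4-dioxane/H2O 1:1, rt
Reagents that add atoms: none
Why: Morita–Baylis–Hillman reaction of an unhindered aliphatic aldehyde attaches the complete methyl acrylate unit (C11–C13) to C7; the racemic carbinol centre is erased in step 3.

Step 3
Reactants: 4 methyl (6E)-8-acetoxy-3-hydroxy-6-methyl-2-methylideneoct-6-enoate
Product: 5 methyl (2Z,6E)-8-acetoxy-2-(bromomethyl)-6-methylocta-2,6-dienoate
Conditions: NBS, Me2S, CH2Cl2, 0 °C → rt
Reagents that add atoms: N-bromosuccinimide, O=C1CCC(=O)N1Br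
Why: Corey–Kim-type activation of the MBH alcohol and bromide delivery with allylic transposition gives the thermodynamically preferred (Z)-2-(bromomethyl)enoate; the preformed bromosulfonium salt does not attack the other alkene.

Step 4
Reactants: 5 methyl (2Z,6E)-8-acetoxy-2-(bromomethyl)-6-methylocta-2,6-dienoate; 6 2-(2-bromoethyl)-2-methyl-1,3-dioxolane
Product: 8 methyl (3R,6E)-8-acetoxy-6-methyl-2-methylidene-3-[2-(2-methyl-1,3-dioxolan-2-yl)ethyl]oct-6-enoate, via Grignard reagent 7 (not isolated)
Conditions: 6, Mg, THF, 25 °C; then slow addition to 5, CuBr·SMe2 (5 mol %), Taniaphos (ferrocenyl diphosphine, 6 mol %), CH2Cl2, −78 °C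
Reagents that add atoms: none
Why: Copper-catalysed enantioselective SN2′ allylic alkylation of an MBH-derived allylic bromide (formally conjugate addition–elimination at C7) regenerates the 2-substituted acrylate and creates C7, whose (R) configuration is set by the chiral diphosphine–copper complex; at −78 °C the allylic acetate and the esters are left alone.

Step 5
Reactants: 8 methyl (3R,6E)-8-acetoxy-6-methyl-2-methylidene-3-[2-(2-methyl-1,3-dioxolan-2-yl)ethyl]oct-6-enoate
Product: 9 methyl (3R,6E)-8-hydroxy-6-methyl-2-methylidene-3-[2-(2-methyl-1,3-dioxolan-2-yl)ethyl]oct-6-enoate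
Conditions: K2CO3 (0.2 equiv), MeOH, 0 °C
Reagents that add atoms: none
Why: Transesterification removes the primary allylic acetate quickly at 0 °C, while the methyl ester is degenerate under methanolysis and the α-substituted acrylate is a poor acceptor for methoxide.

Step 6
Reactants: 9 methyl (3R,6E)-8-hydroxy-6-methyl-2-methylidene-3-[2-(2-methyl-1,3-dioxolan-2-yl)ethyl]oct-6-enoate
Product: 10 methyl (3R,6E)-8-hydroxy-6-methyl-2-methylidene-3-(3-oxobutyl)oct-6-enoate
Conditions: PPTS (0.2 equiv), acetone/H2O 9:1, 50 °C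
Reagents that add atoms: water, O
Why: Mild acid-catalysed ketal hydrolysis frees the methyl ketone (C4 with C3 and C5) without ionising the primary allylic alcohol.

Step 7
Reactants: 10 methyl (3R,6E)-8-hydroxy-6-methyl-2-methylidene-3-(3-oxobutyl)oct-6-enoate
Product: 11 methyl (3R,6E)-6-methyl-2-methylidene-8-oxo-3-(3-oxobutyl)oct-6-enoate
Conditions: MnO2 (15 equiv), CH2Cl2, rt, dark
Reagents that add atoms: none
Why: MnO2 oxidises only the allylic alcohol and keeps the E geometry, giving the β,β-disubstituted enal (C10=C1–C2) just before use.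

Step 8
Reactants: 11 methyl (3R,6E)-6-methyl-2-methylidene-8-oxo-3-(3-oxobutyl)oct-6-enoate
Product: 14 methyl 2-[(2R,4aS,8aR)-4a-methyl-8-oxo-1,2,3,4,4a,5,8,8a-octahydronaphthalen-2-yl]prop-2-enoate, via keto-aldehyde 12 (not isolated), via aldol adduct 13 (not isolated)
Conditions: (R)-2-[diphenyl(trimethylsilyloxy)methyl]pyrrolidine (20 mol %), PhCO2H (20 mol %), toluene (0.02 M), rt; then TsOH·H2O (20 mol %), 40 °C
Reagents that add atoms: none
Why: Proposed new method: the (R)-amine condenses with the enal of 11 to an (E)-iminium ion, the acid-promoted internal enol of the methyl ketone (C4=C5) adds through C5 to the β-carbon C10 (bond C5–C10), and after hydrolysis of the resulting enamine the methyl carbon C3 adds to the freed aldehyde C2 and water is lost (bond C2–C3, enone C2=C3–C4=O); the closest known reaction types are iminium-catalysed Michael additions to β,β-disubstituted enals that create all-carbon quaternary centres and the amine-catalysed Michael/aldol-condensation [3+3] annulation of β-keto esters with enals, neither shown with an unactivated, tethered methyl ketone. Ring B closes in a 6-(enolexo)-exo-trig Michael addition and ring A in a 6-(enolendo)-exo-trig aldol addition followed by dehydration. C10 is controlled by the catalyst, whose diphenyl(silyloxy)methyl group blocks one face of the (E)-iminium ion so that C5 adds to the Si face of C10 (priorities C1 > C9 > CH3), and this should be the matched case because that face is the one reached through a chair with the C7 substituent and the bulky iminium arm equatorial and the methyl group axial. C5 is an enolisable centre next to the C4 ketone and should settle under the acidic conditions in the trans ring fusion (5α-H, 10β-CH3), while C7 is carried in unchanged. The step needs regioselectivity between the two α-carbons of the ketone and between the possible acceptors, and ring size secures both: only C5 can reach C10 through a six-membered transition state (C3 would close an eight-membered ring, attack on the acrylate would be 5-endo), and only C3 can close a six-membered ring onto C2 (C5 would give a four-membered one). The hindered amine is not expected to add to the α-substituted acrylate.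

Step 9
Reactants: 14 methyl 2-[(2R,4aS,8aR)-4a-methyl-8-oxo-1,2,3,4,4a,5,8,8a-octahydronaphthalen-2-yl]prop-2-enoate
Product: 15 methyl 2-[(2R,4aR,8aR)-4a-methyl-8-oxodecahydronaphthalen-2-yl]prop-2-enoate
Conditions: diethyl 2,6-dimethyl-1,4-dihydropyridine-3,5-dicarboxylate (Hantzsch ester, 1.3 equiv), (2S,5S)-5-benzyl-3-methyl-2-(5-methylfuran-2-yl)imidazolidin-4-one trichloroacetate (20 mol %), Et2O, 0 °C → rt
Reagents that add atoms: none
Why: Iminium-catalysed transfer hydrogenation reduces only the alkene conjugated to the ketone, since the acrylate ester cannot form an iminium ion; no new stereocentre forms and C5 stays trans-fused.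

Step 10
Reactants: 15 methyl 2-[(2R,4aR,8aR)-4a-methyl-8-oxodecahydronaphthalen-2-yl]prop-2-enoate
Product: 16 methyl 2-[(2R,4aS,8aR)-4a-methyl-8-{[(trifluoromethyl)sulfonyl]oxy}-1,2,3,4,4a,5,6,8a-octahydronaphthalen-2-yl]prop-2-enoate
Conditions: PhNTf2 (1.2 equiv), then KN(SiMe3)2 (1.1 equiv) added dropwise, THF, −78 °C
Reagents that add atoms: N-phenylbis(trifluoromethanesulfonimide), O=S(=O)(N(c1ccccc1)S(=O)(=O)C(F)(F)F)C(F)(F)F
Why: Kinetic deprotonation by the hindered amide base takes the accessible C3 methylene proton and not the ring-fusion C5–H, and trapping in situ gives the C3=C4 enol triflate before the enolate can meet the acrylate; C5 is not touched.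

Step 11
Reactants: 16 methyl 2-[(2R,4aS,8aR)-4a-methyl-8-{[(trifluoromethyl)sulfonyl]oxy}-1,2,3,4,4a,5,6,8a-octahydronaphthalen-2-yl]prop-2-enoate
Product: 17 methyl 2-[(2R,4aR,8aR)-8-(hydroxymethyl)-4a-methyl-1,2,3,4,4a,5,6,8a-octahydronaphthalen-2-yl]prop-2-enoate
Conditions: Bu3SnCH2OH (1.5 equiv), Pd(PPh3)4 (5 mol %, zerovalent palladium), LiCl (3 equiv), 1,4-dioxane, 95 °C
Reagents that add atoms: (tributylstannyl)methanol, CCCC[Sn](CCCC)(CCCC)CO
Why: Stille coupling of the enol triflate with the hydroxymethyl stannane installs C15 as the free allylic alcohol with the C3=C4 alkene fixed in place; the acrylate is inert to these conditions.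

Step 12
Reactants: 18 4-(tert-butyldimethylsilyloxy)benzaldehyde; 19 methyl bis(2,2,2-trifluoroethyl)phosphonoacetate
Product: 20 methyl (2Z)-3-[4-(tert-butyldimethylsilyloxy)phenyl]prop-2-enoate
Conditions: 19, KN(SiMe3)2, 18-crown-6, THF, −78 °C; then 18, dark
Reagents that add atoms: none
Why: Still–Gennari olefination of an aromatic aldehyde with the trifluoroethyl phosphonate under dissociating conditions gives the Z-enoate by kinetic control.

Step 13
Reactants: 20 methyl (2Z)-3-[4-(tert-butyldimethylsilyloxy)phenyl]prop-2-enoate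
Product: 21 (2Z)-3-(4-hydroxyphenyl)prop-2-enoic acid
Conditions: LiOH (4 equiv), THF/MeOH/H2O, rt, dark; then 1 M HCl
Reagents that add atoms: lithium hydroxide, [Li+].[OH-]
Why: Saponification cleaves the methyl ester and the aryl silyl ether in one operation without touching the Z-alkene, which has no thermal isomerisation pathway at rt.

Step 14
Reactants: 17 methyl 2-[(2R,4aR,8aR)-8-(hydroxymethyl)-4a-methyl-1,2,3,4,4a,5,6,8a-octahydronaphthalen-2-yl]prop-2-enoate; 21 (2Z)-3-(4-hydroxyphenyl)prop-2-enoic acid
Product: 22 methyl 2-[(2R,4aR,8aR)-8-({[(2Z)-3-(4-hydroxyphenyl)prop-2-enoyl]oxy}methyl)-4a-methyl-1,2,3,4,4a,5,6,8a-octahydronaphthalen-2-yl]prop-2-enoate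
Conditions: PPh3 (1.3 equiv), DIAD (1.3 equiv), THF, 0 °C → rt, dark
Reagents that add atoms: none
Why: Mitsunobu esterification activates the primary allylic alcohol rather than the acid, so the Z-cinnamate is never an acylating species that could isomerise, and the carboxylic acid (far more acidic than the phenol) should be the nucleophile that displaces at C15 by SN2.

**Compound list**

1 | geranyl acetate, (2E)-3,7-dimethylocta-2,6-dien-1-yl acetate | CC(C)=CCC/C(C)=C/COC(C)=O | starting material
2 | (2E)-3-methyl-6-oxohex-2-en-1-yl acetate | O=CCC/C(C)=C/COC(C)=O | intermediate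
3 | methyl acrylate | C=CC(=O)OC | starting material
4 | methyl (6E)-8-acetoxy-3-hydroxy-6-methyl-2-methylideneoct-6-enoate (racemic carbinol) | C=C(C(=O)OC)C(O)CC/C(C)=C/COC(C)=O | intermediate
5 | methyl (2Z,6E)-8-acetoxy-2-(bromomethyl)-6-methylocta-2,6-dienoate | BrC/C(C(=O)OC)=C\CC/C(C)=C/COC(C)=O | intermediate
6 | 2-(2-bromoethyl)-2-methyl-1,3-dioxolane | BrCCC1(C)OCCO1 | starting material
7 | [2-(2-methyl-1,3-dioxolan-2-yl)ethyl]magnesium bromide | Br[Mg]CCC1(C)OCCO1 | intermediate
8 | methyl (3R,6E)-8-acetoxy-6-methyl-2-methylidene-3-[2-(2-methyl-1,3-dioxolan-2-yl)ethyl]oct-6-enoate | C=C(C(=O)OC)[C@@H](CCC1(C)OCCO1)CC/C(C)=C/COC(C)=O | intermediate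
9 | methyl (3R,6E)-8-hydroxy-6-methyl-2-methylidene-3-[2-(2-methyl-1,3-dioxolan-2-yl)ethyl]oct-6-enoate | C=C(C(=O)OC)[C@@H](CCC1(C)OCCO1)CC/C(C)=C/CO | intermediate
10 | methyl (3R,6E)-8-hydroxy-6-methyl-2-methylidene-3-(3-oxobutyl)oct-6-enoate | C=C(C(=O)OC)[C@@H](CCC(C)=O)CC/C(C)=C/CO | intermediate
11 | methyl (3R,6E)-6-methyl-2-methylidene-8-oxo-3-(3-oxobutyl)oct-6-enoate (keto-enal) | C=C(C(=O)OC)[C@@H](CCC(C)=O)CC/C(C)=C/C=O | intermediate
12 | methyl 2-[(1R,3R,4S)-3-acetyl-4-methyl-4-(2-oxoethyl)cyclohexyl]prop-2-enoate (Michael adduct; acetyl and oxoethyl trans, both equatorial) | C=C(C(=O)OC)[C@@H]1CC[C@@](C)(CC=O)[C@H](C(C)=O)C1 | intermediate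
13 | methyl 2-[6-hydroxy-4a-methyl-8-oxodecahydronaphthalen-2-yl]prop-2-enoate (aldol adduct, trans-fused as in 14, carbinol configuration immaterial) | C=C(C(=O)OC)[C@@H]1CC[C@@]2(C)CC(O)CC(=O)[C@@H]2C1 | intermediate
14 | methyl 2-[(2R,4aS,8aR)-4a-methyl-8-oxo-1,2,3,4,4a,5,8,8a-octahydronaphthalen-2-yl]prop-2-enoate (15-nor-eudesma-2,11(13)-dien-4-one ester; 5α-H, 10β-CH3) | C=C(C(=O)OC)[C@@H]1CC[C@@]2(C)CC=CC(=O)[C@@H]2C1 | intermediate
15 | methyl 2-[(2R,4aR,8aR)-4a-methyl-8-oxodecahydronaphthalen-2-yl]prop-2-enoate | C=C(C(=O)OC)[C@@H]1CC[C@@]2(C)CCCC(=O)[C@@H]2C1 | intermediate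
16 | methyl 2-[(2R,4aS,8aR)-4a-methyl-8-{[(trifluoromethyl)sulfonyl]oxy}-1,2,3,4,4a,5,6,8a-octahydronaphthalen-2-yl]prop-2-enoate | C=C(C(=O)OC)[C@@H]1CC[C@@]2(C)CCC=C(OS(=O)(=O)C(F)(F)F)[C@@H]2C1 | intermediate
17 | methyl 2-[(2R,4aR,8aR)-8-(hydroxymethyl)-4a-methyl-1,2,3,4,4a,5,6,8a-octahydronaphthalen-2-yl]prop-2-enoate | C=C(C(=O)OC)[C@@H]1CC[C@@]2(C)CCC=C(CO)[C@@H]2C1 | intermediate
18 | 4-(tert-butyldimethylsilyloxy)benzaldehyde | O=Cc1ccc(O[Si](C)(C)C(C)(C)C)cc1 | starting material
19 | methyl bis(2,2,2-trifluoroethyl)phosphonoacetate | COC(=O)CP(=O)(OCC(F)(F)F)OCC(F)(F)F | starting material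
20 | methyl (2Z)-3-[4-(tert-butyldimethylsilyloxy)phenyl]prop-2-enoate | COC(=O)/C=C\c1ccc(O[Si](C)(C)C(C)(C)C)cc1 | intermediate
21 | (2Z)-3-(4-hydroxyphenyl)prop-2-enoic acid | OC(=O)/C=C\c1ccc(O)cc1 | intermediate
22 | methyl 2-[(2R,4aR,8aR)-8-({[(2Z)-3-(4-hydroxyphenyl)prop-2-enoyl]oxy}methyl)-4a-methyl-1,2,3,4,4a,5,6,8a-octahydronaphthalen-2-yl]prop-2-enoate (CNP0161949.2) | C=C(C(=O)OC)[C@@H]1CC[C@@]2(C)CCC=C(COC(=O)/C=C\c3ccc(O)cc3)[C@@H]2C1 | target

**Totals**

Total steps: 14. Longest linear sequence: 12 (steps 1–11 and 14).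

**Steps most likely to fail**

Step 8 (Proposed new method). What may go wrong: the unactivated ketone enol is too weak a nucleophile for the hindered iminium ion, so no conjugate addition occurs; or facial selectivity at C10 is poor after E/Z equilibration of the iminium ion through its dienamine. The fallback sets out from 11 and comes back at 14. The chiral amine is dropped and the annulation is run as a classical, substrate-controlled enolate process: 11 with NaOMe (0.3 equiv) in MeOH at 0 °C → rt should undergo intramolecular Michael addition of the thermodynamic ketone enolate to the enal and Robinson-type aldol condensation in the same medium. C10 is then set only by the chair with the C7 substituent equatorial, so 14 is expected together with its C10 epimer, the cis-fused enone 10-epi-14 F1, from which it is separated by chromatography.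

Step 4. What may go wrong: loss of enantioselectivity through the uncatalysed reaction of the Grignard reagent with the activated allylic bromide, or direct SN2 substitution. The fallback sets out from 2 and comes back at 9. The stereocentre is made by conjugate addition instead of allylic substitution, and the acrylate is built afterwards. Knoevenagel condensation of 2 with dimethyl malonate (TiCl4, pyridine, THF, 0 °C) gives dimethyl 2-[(4E)-6-acetoxy-4-methylhex-4-en-1-ylidene]propanedioate F2. Grignard reagent 7 is converted with ZnCl2 (0.5 equiv) into bis[2-(2-methyl-1,3-dioxolan-2-yl)ethyl]zinc F3, which has no background reaction and should add to F2 under Cu(OTf)2/chiral phosphoramidite catalysis (toluene, −30 °C) to give dimethyl 2-[(3R,6E)-8-acetoxy-6-methyl-1-(2-methyl-1,3-dioxolan-2-yl)oct-6-en-3-yl]propanedioate F4. KOH (2.2 equiv, MeOH/H2O, 0 °C → rt) cleaves the acetate and one ester to (3R,6E)-8-hydroxy-2-(methoxycarbonyl)-6-methyl-3-[2-(2-methyl-1,3-dioxolan-2-yl)ethyl]oct-6-enoic acid F5. Decarboxylative Mannich methylenation (paraformaldehyde, Et2NH, EtOAc, reflux) then turns the half-ester into the acrylate, which is alcohol 9.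

Step 10. What may go wrong: the base attacks the acrylate (conjugate addition, or γ-deprotonation with loss of the C7 configuration), or enolisation goes toward C5. The fallback sets out from 15 and comes back at 17, and uses no strong base and no triflate. Takai–Lombardo methylenation of the ketone (Zn, CH2Br2, TiCl4, THF/CH2Cl2, 0 °C → rt; esters tolerated) gives methyl eudesma-4(15),11(13)-dien-12-oate F6. mCPBA (NaHCO3, CH2Cl2, 0 °C) epoxidises only the electron-rich exocyclic alkene, giving the spiro-epoxide F7 (expected 4α,15-epoxide; configuration immaterial). TMSOTf/DBU (toluene, −78 → 0 °C) opens it with loss of a C3 proton to the allylic trimethylsilyl ether F8. Citric acid in MeOH releases 17.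

**Further compounds**

F1 | step 8 | methyl 2-[(2R,4aR,8aR)-4a-methyl-8-oxo-1,2,3,4,4a,5,8,8a-octahydronaphthalen-2-yl]prop-2-enoate (10-epi-14, cis-fused) | C=C(C(=O)OC)[C@@H]1CC[C@]2(C)CC=CC(=O)[C@@H]2C1
F2 | step 4 | dimethyl 2-[(4E)-6-acetoxy-4-methylhex-4-en-1-ylidene]propanedioate | COC(=O)C(C(=O)OC)=CCC/C(C)=C/COC(C)=O
F3 | step 4 | bis[2-(2-methyl-1,3-dioxolan-2-yl)ethyl]zinc | CC1(CC[Zn]CCC2(C)OCCO2)OCCO1
F4 | step 4 | dimethyl 2-[(3R,6E)-8-acetoxy-6-methyl-1-(2-methyl-1,3-dioxolan-2-yl)oct-6-en-3-yl]propanedioate | COC(=O)C(C(=O)OC)[C@@H](CCC1(C)OCCO1)CC/C(C)=C/COC(C)=O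
F5 | step 4 | (3R,6E)-8-hydroxy-2-(methoxycarbonyl)-6-methyl-3-[2-(2-methyl-1,3-dioxolan-2-yl)ethyl]oct-6-enoic acid (mixture at C2) | COC(=O)C(C(=O)O)[C@@H](CCC1(C)OCCO1)CC/C(C)=C/CO
F6 | step 10 | methyl 2-[(2R,4aR,8aS)-4a-methyl-8-methylidenedecahydronaphthalen-2-yl]prop-2-enoate (methyl eudesma-4(15),11(13)-dien-12-oate) | C=C(C(=O)OC)[C@@H]1CC[C@@]2(C)CCCC(=C)[C@@H]2C1
F7 | step 10 | methyl eudesm-11(13)-en-12-oate 4α,15-epoxide (spiro-oxirane at C4) | C=C(C(=O)OC)[C@@H]1CC[C@@]2(C)CCC[C@]3(CO3)[C@@H]2C1
F8 | step 10 | methyl 2-[(2R,4aR,8aR)-4a-methyl-8-{[(trimethylsilyl)oxy]methyl}-1,2,3,4,4a,5,6,8a-octahydronaphthalen-2-yl]prop-2-enoate | C=C(C(=O)OC)[C@@H]1CC[C@@]2(C)CCC=C(CO[Si](C)(C)C)[C@@H]2C1
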